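Numbering: butane chain C1–C4 (C1H2OH on C2, C4H2OH on C3); ring A is the guaiacyl ring on the benzylic carbon at C3, ring B the one on the benzylic carbon at C2.
Enabling feature: C2 is fully substituted and holds O, C1H2OH and CH2–ring B, the pattern left when a 1,1-disubstituted alkenyl boronate takes a hydroxymethyl equivalent at its boron-bearing carbon and an aryl group at its terminal CH2.
Retrosynthesis: C2–O and C1–O go back to C2–B and C1–Si; C1–C2 and CH2–C(aryl, ring B) are then cut together, giving an alkenyl pinacol boronate (C2–C4 with ring A), a silylmethyl Grignard reagent and an aryl triflate; the boronate is cut at C2–B, at the alkyne carbon and at C3–C4.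
Forward: ring A–CH2–C3 (arylpropanoic acid), then C3–C4 (benzyloxymethylation), then the terminal carbon (alkyne) and boron, then C1–C2 and CH2–ring B in one three-component coupling; the chain stays acyclic throughout.
Stereochemistry: C3 from an auxiliary-controlled Evans alkylation; C2 from the chiral ferrocenyl bisphosphine on palladium in the coupling, carried into the C–O bond by stereoretentive oxidation.

Key step: step 11

Assumption: the (S,S,Rp,Rp) enantiomer of the ferrocenyl bisphosphine (MandyPhos) is taken as the one that puts palladium on the Re face at C2; both enantiomers are commercial, so the antipode is used if a model coupling shows the opposite sense.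

Step 1
Reactants: 1 4-benzyloxy-3-methoxybenzaldehyde (O-benzylvanillin); 2 Meldrum's acid
Product: 5 3-(4-benzyloxy-3-methoxyphenyl)propanoic acid, via arylidene Meldrum's acid 3 (not isolated), via benzyl Meldrum's acid 4 (not isolated)
Conditions: HCO2H/Et3N (5:2), 95–100 °C; aq. HCl work-up
Reagents that add atoms: none
Why: Knoevenagel condensation, conjugate hydride transfer from formate to the arylidene and hydrolytic decarboxylation run in one pot, and the benzyl ether is safe because no hydrogenation catalyst is present.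

Step 2
Reactants: 5 3-(4-benzyloxy-3-methoxyphenyl)propanoic acid; 6 (S)-4-benzyl-2-oxazolidinone
Product: 8 (S)-4-benzyl-3-[3-(4-benzyloxy-3-methoxyphenyl)propanoyl]oxazolidin-2-one, via mixed pivalic anhydride 7 (not isolated)
Conditions: PivCl, Et3N, THF, −20 °C; then LiCl, 6, −20 °C → rt
Reagents that add atoms: none
Why: N-acylation of the oxazolidinone by a mixed anhydride occurs at the less hindered acyl carbon and needs no strong base.

Step 3
Reactants: 8 (S)-4-benzyl-3-[3-(4-benzyloxy-3-methoxyphenyl)propanoyl]oxazolidin-2-one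
Product: 10 (4S)-4-benzyl-3-[(2R)-2-(benzyloxymethyl)-3-(4-benzyloxy-3-methoxyphenyl)propanoyl]oxazolidin-2-one, via titanium enolate 9 (not isolated)
Conditions: TiCl4, i-Pr2NEt, CH2Cl2, 0 °C; then BnOCH2Cl, 0 °C
Reagents that add atoms: benzyl chloromethyl ether, ClCOCc1ccccc1
Why: In this Evans alkylation the chelated (Z)-titanium enolate is shielded on one face by the auxiliary benzyl group, so the benzyloxymethyl electrophile adds to the open face and sets C3 (R in the imide).

Step 4
Reactants: 10 (4S)-4-benzyl-3-[(2R)-2-(benzyloxymethyl)-3-(4-benzyloxy-3-methoxyphenyl)propanoyl]oxazolidin-2-one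
Product: 11 (2S)-3-(benzyloxy)-2-(4-benzyloxy-3-methoxybenzyl)propan-1-ol
Conditions: LiBH4, H2O (1 equiv), Et2O, 0 °C
Reagents that add atoms: none
Why: Reductive cleavage of the imide by borohydride attack at the exocyclic carbonyl frees the primary alcohol without touching C3 and returns the auxiliary.

Step 5
Reactants: 11 (2S)-3-(benzyloxy)-2-(4-benzyloxy-3-methoxybenzyl)propan-1-ol
Product: 12 (2R)-3-(benzyloxy)-2-(4-benzyloxy-3-methoxybenzyl)propanal
Conditions: Dess–Martin periodinane, CH2Cl2, 0 °C → rt; crude aldehyde used at once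
Reagents that add atoms: none
Why: Dess–Martin oxidation is fast and non-basic, so the α-stereocentre of the β-benzyloxy aldehyde should not enolise.

Step 6
Reactants: 12 (2R)-3-(benzyloxy)-2-(4-benzyloxy-3-methoxybenzyl)propanal
Product: 13 1-(benzyloxy)-4-[(2S)-2-(benzyloxymethyl)but-3-yn-1-yl]-2-methoxybenzene
Conditions: dimethyl (1-diazo-2-oxopropyl)phosphonate, K2CO3, MeOH, 0 °C → rt
Reagents that add atoms: dimethyl (1-diazo-2-oxopropyl)phosphonate, CC(=O)C(=[N+]=[N-])P(=O)(OC)OC
Why: Ohira–Bestmann (Seyferth–Gilbert) homologation converts α-branched β-alkoxy aldehydes into terminal alkynes under mild carbonate conditions that normally leave the α-centre intact.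

Step 7
Reactants: 13 1-(benzyloxy)-4-[(2S)-2-(benzyloxymethyl)but-3-yn-1-yl]-2-methoxybenzene
Product: 15 2-[(3S)-4-(benzyloxy)-3-(4-benzyloxy-3-methoxybenzyl)but-1-en-2-yl]-4,4,5,5-tetramethyl-1,3,2-dioxaborolane, via alkenylalane 14 (not isolated)
Conditions: NiCl2(dppp) (3 mol%; dppp = Ph2P(CH2)3PPh2), i-Bu2AlH, THF, 0 °C → rt; then MeOBpin, 0 → 80 °C
Reagents that add atoms: 2-methoxy-4,4,5,5-tetramethyl-1,3,2-dioxaborolane, COB1OC(C)(C)C(C)(C)O1
Why: Nickel-catalysed α-selective (Markovnikov) hydroalumination of an alkyl-substituted terminal alkyne puts aluminium on the internal carbon, and aluminium-to-boron exchange with the methoxyborane gives the 1,1-disubstituted alkenyl boronate.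

Step 8
Reactants: 1 4-benzyloxy-3-methoxybenzaldehyde (O-benzylvanillin)
Product: 17 4-benzyloxy-3-methoxyphenol, via aryl formate 16 (not isolated)
Conditions: mCPBA, CH2Cl2, rt; then K2CO3 (cat.), MeOH, rt
Reagents that add atoms: meta-chloroperoxybenzoic acid, OOC(=O)c1cccc(Cl)c1
Why: In this Dakin-type Baeyer–Villiger oxidation the electron-rich aryl group migrates to oxygen, and methanolysis of the formate frees the phenol.

Step 9
Reactants: 17 4-benzyloxy-3-methoxyphenol
Product: 18 4-benzyloxy-3-methoxyphenyl trifluoromethanesulfonate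
Conditions: Tf2O, pyridine, CH2Cl2, 0 °C
Reagents that add atoms: trifluoromethanesulfonic anhydride, O=S(=O)(OS(=O)(=O)C(F)(F)F)C(F)(F)F
Why: O-Sulfonylation of a phenol with triflic anhydride and pyridine is a standard route to aryl triflates.

Step 10
Reactants: 19 (chloromethyl)isopropoxydimethylsilane
Product: 20 (isopropoxydimethylsilyl)methylmagnesium chloride (titrated THF solution)
Conditions: Mg turnings, BrCH2CH2Br (cat.), THF, reflux
Reagents that add atoms: magnesium, [Mg]
Why: Direct magnesium insertion into the C–Cl bond gives this established hydroxymethyl-anion equivalent, whose Si–O bond survives Grignard formation.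

Step 11
Reactants: 15 2-[(3S)-4-(benzyloxy)-3-(4-benzyloxy-3-methoxybenzyl)but-1-en-2-yl]-4,4,5,5-tetramethyl-1,3,2-dioxaborolane; 20 (isopropoxydimethylsilyl)methylmagnesium chloride; 18 4-benzyloxy-3-methoxyphenyl trifluoromethanesulfonate
Product: 22 2-[(2S,3S)-4-(benzyloxy)-1-(4-benzyloxy-3-methoxyphenyl)-3-(4-benzyloxy-3-methoxybenzyl)-2-{[isopropoxy(dimethyl)silyl]methyl}butan-2-yl]-4,4,5,5-tetramethyl-1,3,2-dioxaborolane, via boron ate complex 21 (not isolated)
Conditions: 15 + 20, THF, 0 °C → rt; then NaOTf, 18, Pd(OAc)2 (3 mol%), (S,S,Rp,Rp)-1,1'-bis[bis(4-methoxy-3,5-dimethylphenyl)phosphino]-2,2'-bis[(dimethylamino)(phenyl)methyl]ferrocene (3.6 mol%), THF/DMSO, 60 °C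
Reagents that add atoms: none
Why: The Grignard reagent 20 adds to boron of 15 to give the four-coordinate borate 21, and oxidative addition of triflate 18 to zerovalent palladium gives a cationic aryl complex of divalent palladium that binds the alkene of 21. The silylmethyl group then shifts from boron to C2 anti to the metal while palladium bonds to the terminal CH2, and reductive elimination joins that CH2 to ring B; the closest known reaction type is the enantioselective conjunctive cross-coupling of α-substituted alkenyl boron ate complexes with aryl triflates to tertiary boronic esters. No ring is closed. The new stereocentre C2 is controlled by the ferrocenyl bisphosphine, which places palladium on the Re face at C2 (C3 > terminal CH2 > B) so that the migrating carbon enters from the Si face, and catalyst control is relied on to override any bias from the resident C3 centre. The step needs the metallate shift to beat direct Suzuki–Miyaura transfer and β-hydride elimination: the triflate electrophile with NaOTf as chloride scavenger keeps palladium cationic and alkene-bound, the silylmethyl group is the only carbon ligand on boron that can migrate, and C2 is fully substituted after the shift so the alkylpalladium has no β-hydrogen.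

Step 12
Reactants: 22 tertiary pinacol boronate (full name in step 11 and in the list)
Product: 24 (2R,3R)-4-(benzyloxy)-2,3-bis(4-benzyloxy-3-methoxybenzyl)butane-1,2-diol, via β-hydroxysilane 23 (not isolated)
Conditions: 30% aq. H2O2, KF, KHCO3, THF/MeOH (1:1), rt → 50 °C
Reagents that add atoms: hydrogen peroxide, OO
Why: Boronate oxidation and Tamao oxidation both move carbon from the heteroatom to peroxide oxygen with retention, so C2 keeps its configuration, and the β-hydroxy(alkoxy)silane 23 is of the same kind as the ketone adducts of this Grignard reagent that are routinely oxidised to 1,2-diols under these conditions.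

Step 13
Reactants: 24 (2R,3R)-4-(benzyloxy)-2,3-bis(4-benzyloxy-3-methoxybenzyl)butane-1,2-diol
Product: 25 (2R,3R)-2,3-bis(4-hydroxy-3-methoxybenzyl)butane-1,2,4-triol (CNP0129855.2)
Conditions: H2 (1 atm), 10% Pd/C, EtOAc/MeOH, rt
Reagents that add atoms: none
Why: Catalytic hydrogenolysis cleaves the two aryl benzyl ethers and the alkyl benzyl ether, while the tertiary alcohol is homobenzylic and therefore not subject to C–O hydrogenolysis.

Compound list
1 | 4-benzyloxy-3-methoxybenzaldehyde (O-benzylvanillin) | COc1cc(C=O)ccc1OCc1ccccc1 | starting material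
2 | Meldrum's acid (2,2-dimethyl-1,3-dioxane-4,6-dione) | CC1(C)OC(=O)CC(=O)O1 | starting material
3 | 5-(4-benzyloxy-3-methoxybenzylidene) Meldrum's acid | COc1cc(C=C2C(=O)OC(C)(C)OC2=O)ccc1OCc1ccccc1 | intermediate
4 | 5-(4-benzyloxy-3-methoxybenzyl) Meldrum's acid | COc1cc(CC2C(=O)OC(C)(C)OC2=O)ccc1OCc1ccccc1 | intermediate
5 | 3-(4-benzyloxy-3-methoxyphenyl)propanoic acid | COc1cc(CCC(=O)O)ccc1OCc1ccccc1 | intermediate
6 | (S)-4-benzyl-2-oxazolidinone | O=C1N[C@@H](Cc2ccccc2)CO1 | starting material
7 | mixed anhydride of 5 with pivalic acid | COc1cc(CCC(=O)OC(=O)C(C)(C)C)ccc1OCc1ccccc1 | intermediate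
8 | (S)-4-benzyl-3-[3-(4-benzyloxy-3-methoxyphenyl)propanoyl]oxazolidin-2-one | COc1cc(CCC(=O)N2[C@@H](Cc3ccccc3)COC2=O)ccc1OCc1ccccc1 | intermediate
9 | trichlorotitanium (Z)-enolate of 8 | COc1cc(C/C=C(\O[Ti](Cl)(Cl)Cl)N2[C@@H](Cc3ccccc3)COC2=O)ccc1OCc1ccccc1 | intermediate
10 | (4S)-4-benzyl-3-[(2R)-2-(benzyloxymethyl)-3-(4-benzyloxy-3-methoxyphenyl)propanoyl]oxazolidin-2-one | COc1cc(C[C@H](COCc2ccccc2)C(=O)N2[C@@H](Cc3ccccc3)COC2=O)ccc1OCc1ccccc1 | intermediate
11 | (2S)-3-(benzyloxy)-2-(4-benzyloxy-3-methoxybenzyl)propan-1-ol | COc1cc(C[C@H](COCc2ccccc2)CO)ccc1OCc1ccccc1 | intermediate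
12 | (2R)-3-(benzyloxy)-2-(4-benzyloxy-3-methoxybenzyl)propanal | COc1cc(C[C@H](COCc2ccccc2)C=O)ccc1OCc1ccccc1 | intermediate
13 | 1-(benzyloxy)-4-[(2S)-2-(benzyloxymethyl)but-3-yn-1-yl]-2-methoxybenzene | COc1cc(C[C@H](COCc2ccccc2)C#C)ccc1OCc1ccccc1 | intermediate
14 | [(3R)-4-(benzyloxy)-3-(4-benzyloxy-3-methoxybenzyl)but-1-en-2-yl]diisobutylalane | COc1cc(C[C@H](COCc2ccccc2)C(=C)[Al](CC(C)C)CC(C)C)ccc1OCc1ccccc1 | intermediate
15 | 2-[(3S)-4-(benzyloxy)-3-(4-benzyloxy-3-methoxybenzyl)but-1-en-2-yl]-4,4,5,5-tetramethyl-1,3,2-dioxaborolane | C=C(B1OC(C)(C)C(C)(C)O1)[C@H](Cc1ccc(OCc2ccccc2)c(OC)c1)COCc1ccccc1 | intermediate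
16 | 4-benzyloxy-3-methoxyphenyl formate | COc1cc(OC=O)ccc1OCc1ccccc1 | intermediate
17 | 4-benzyloxy-3-methoxyphenol | COc1cc(O)ccc1OCc1ccccc1 | intermediate
18 | 4-benzyloxy-3-methoxyphenyl trifluoromethanesulfonate | COc1cc(OS(=O)(=O)C(F)(F)F)ccc1OCc1ccccc1 | intermediate
19 | (chloromethyl)isopropoxydimethylsilane | CC(C)O[Si](C)(C)CCl | starting material
20 | (isopropoxydimethylsilyl)methylmagnesium chloride | CC(C)O[Si](C)(C)C[Mg]Cl | intermediate
21 | chloromagnesium alkenyl[(isopropoxydimethylsilyl)methyl](pinacolato)borate from 15 and 20 | C=C([C@H](Cc1ccc(OCc2ccccc2)c(OC)c1)COCc1ccccc1)[B-]1(C[Si](C)(C)OC(C)C)OC(C)(C)C(C)(C)O1.[Mg+]Cl | intermediate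
22 | 2-[(2S,3S)-4-(benzyloxy)-1-(4-benzyloxy-3-methoxyphenyl)-3-(4-benzyloxy-3-methoxybenzyl)-2-{[isopropoxy(dimethyl)silyl]methyl}butan-2-yl]-4,4,5,5-tetramethyl-1,3,2-dioxaborolane | COc1cc(C[C@H](COCc2ccccc2)[C@@](B2OC(C)(C)C(C)(C)O2)(C[Si](C)(C)OC(C)C)Cc2ccc(OCc3ccccc3)c(OC)c2)ccc1OCc1ccccc1 | intermediate
23 | (2R,3R)-4-(benzyloxy)-1-(4-benzyloxy-3-methoxyphenyl)-3-(4-benzyloxy-3-methoxybenzyl)-2-{[isopropoxy(dimethyl)silyl]methyl}butan-2-ol | COc1cc(C[C@H](COCc2ccccc2)[C@@](O)(C[Si](C)(C)OC(C)C)Cc2ccc(OCc3ccccc3)c(OC)c2)ccc1OCc1ccccc1 | intermediate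
24 | (2R,3R)-4-(benzyloxy)-2,3-bis(4-benzyloxy-3-methoxybenzyl)butane-1,2-diol | COc1cc(C[C@H](COCc2ccccc2)[C@@](O)(CO)Cc2ccc(OCc3ccccc3)c(OC)c2)ccc1OCc1ccccc1 | intermediate
25 | (2R,3R)-2,3-bis(4-hydroxy-3-methoxybenzyl)butane-1,2,4-triol | COc1cc(C[C@H](CO)[C@@](O)(CO)Cc2ccc(O)c(OC)c2)ccc1O | target

Total step count: 13. Longest linear sequence: 10 steps (steps 1–7 and 11–13); steps 8–9 and step 10 supply the triflate and the Grignard reagent.

Steps most likely to fail

Step 11. The branched substituent next to the alkene may slow palladium binding, so that direct Suzuki–Miyaura transfer takes over, or the ligand and the C3 centre may oppose each other and give poor facial selectivity at C2. The fallback sets out from 15 and comes back at 24, using only known reactions. Matteson homologation of 15 with chloromethyllithium (ICH2Cl, n-BuLi, THF, −78 °C → rt) would give the allyl pinacol boronate F1, and H2O2/NaOH would oxidise it to the 2-substituted allylic alcohol F2. Sharpless asymmetric epoxidation (Ti(OiPr)4, D-(−)-diethyl tartrate, t-BuOOH, 4 Å sieves, CH2Cl2, −20 °C) would deliver oxygen to the face that gives the 2,2-disubstituted epoxy alcohol F3 with the C2 configuration of the target. Opening of the unsubstituted oxirane CH2 with (4-benzyloxy-3-methoxyphenyl)magnesium bromide F4 (from commercial 1-(benzyloxy)-4-bromo-2-methoxybenzene and Mg; CuBr·SMe2 cat., THF, −30 °C) would then give diol 24.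

Step 7. Hydroalumination at the branched alkyne may lose its internal regioselectivity, or i-Bu2AlH may deprotonate the alkyne instead of adding. The fallback sets out from 13 and comes back at 15. Gold-catalysed Markovnikov hydration (Ph3PAuCl, AgOTf, aqueous dioxane) would give the methyl ketone F5. Kinetic enolisation on the methyl side and trapping (KN(SiMe3)2, PhNTf2, THF, −78 °C) would give the 1,1-disubstituted alkenyl triflate F6. Miyaura borylation (B2pin2, PdCl2(PPh3)2, PPh3, KOPh, toluene, 50 °C) would convert F6 into 15 with no regiochemical ambiguity.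

Step 6. Carbonate in methanol may enolise the aldehyde before homologation, eroding the C3 configuration or expelling benzyloxide by β-elimination. The fallback sets out from 12 and comes back at 13 by a Corey–Fuchs sequence that exposes the aldehyde to no base. CBr4/PPh3 (CH2Cl2, 0 °C) would give the 1,1-dibromoalkene F7; n-BuLi (2 equiv, THF, −78 °C) followed by aqueous quench would give alkyne 13.

Further compounds
F1 | step 11 | 2-[(3S)-4-(benzyloxy)-3-(4-benzyloxy-3-methoxybenzyl)-2-methylenebutyl]-4,4,5,5-tetramethyl-1,3,2-dioxaborolane (allyl pinacol boronate) | C=C(CB1OC(C)(C)C(C)(C)O1)[C@H](Cc1ccc(OCc2ccccc2)c(OC)c1)COCc1ccccc1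
F2 | step 11 | (3S)-4-(benzyloxy)-3-(4-benzyloxy-3-methoxybenzyl)-2-methylenebutan-1-ol (allylic alcohol) | C=C(CO)[C@H](Cc1ccc(OCc2ccccc2)c(OC)c1)COCc1ccccc1
F3 | step 11 | {(2R)-2-[(2R)-1-(benzyloxy)-3-(4-benzyloxy-3-methoxyphenyl)propan-2-yl]oxiran-2-yl}methanol (epoxy alcohol) | OC[C@@]1(CO1)[C@H](Cc2ccc(OCc3ccccc3)c(OC)c2)COCc2ccccc2
F4 | step 11 | (4-benzyloxy-3-methoxyphenyl)magnesium bromide | COc1cc([Mg]Br)ccc1OCc1ccccc1
F5 | step 7 | (3R)-4-(benzyloxy)-3-(4-benzyloxy-3-methoxybenzyl)butan-2-one (methyl ketone) | CC(=O)[C@H](Cc1ccc(OCc2ccccc2)c(OC)c1)COCc1ccccc1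
F6 | step 7 | (3R)-4-(benzyloxy)-3-(4-benzyloxy-3-methoxybenzyl)but-1-en-2-yl trifluoromethanesulfonate (alkenyl triflate) | C=C(OS(=O)(=O)C(F)(F)F)[C@H](Cc1ccc(OCc2ccccc2)c(OC)c1)COCc1ccccc1
F7 | step 6 | 1-(benzyloxy)-4-[(2S)-2-(benzyloxymethyl)-4,4-dibromobut-3-en-1-yl]-2-methoxybenzene (dibromoalkene) | BrC(Br)=C[C@H](Cc1ccc(OCc2ccccc2)c(OC)c1)COCc1ccccc1
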